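## Retrosynthetic overview
- Key disconnection is N1–C2, a C–N bond. The aniline nitrogen of an ortho-amino-β-bromo-β-arylenamine attacks the enamine CH and Me2NH leaves. The amine comes from a nitro group.
- C3–Br is set earlier, by brominating the acyclic nitrostyryl enamine at its only nucleophilic carbon, before the pyrrole ring exists.
- The enamine comes from 2,4-dibromo-6-nitrotoluene and DMF-DMA, which supplies C2.
- C4–Br and C6–Br come from double bromination of 2-nitrotoluene, where CH3 (ortho/para) and NO2 (meta) direct to the same two positions.
- Ring order: the benzene ring is bought, and the pyrrole ring is formed last, in the final flask.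

Assumption: the target has no stereocentre or stereoaxis, so it is one achiral compound and no enantiomer question arises. Only the C=C geometry of the enamine intermediates is specified.

## Route

Step 1
Reactants: 1 2-nitrotoluene
Product: 4 2,4-dibromo-6-nitrotoluene, via 4-bromo-2-nitrotoluene 2 (not isolated), via 2-bromo-6-nitrotoluene 3 (not isolated)
Conditions: NBS (2.2 equiv), conc. H2SO4, 60 °C, dark, 3–5 h
Reagents that add atoms: N-bromosuccinimide (NBS), O=C1CCC(=O)N1Br
Why: Electrophilic aromatic bromination of a deactivated arene by protonated NBS, in which CH3 and NO2 both direct to C4 and C6, so monobromides 2 and 3 converge on the same dibromide, the twice-deactivated product resists a third bromination, and no stereocentre is formed.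

Step 2
Reactants: 4 2,4-dibromo-6-nitrotoluene
Product: 5 (E)-2-(2,4-dibromo-6-nitrophenyl)-N,N-dimethylethen-1-amine
Conditions: DMF-DMA (3 equiv), DMF, 110 °C, N2, 12 h, MeOH distilled off; concentrate and triturate
Reagents that add atoms: N,N-dimethylformamide dimethyl acetal (DMF-DMA), COC(OC)N(C)C
Why: Leimgruber–Batcho aminomethylenation, in which methoxide released from DMF-DMA removes a CH3 proton acidified by the ortho-nitro group and the two bromines, and the benzylic anion condenses with the methoxymethylene iminium ion with loss of two MeOH to give the E-enamine, while both aryl bromides sit meta to NO2 and are therefore inert to substitution.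

Step 3
Reactants: 5 (E)-2-(2,4-dibromo-6-nitrophenyl)-N,N-dimethylethen-1-amine
Product: 8 3,4,6-tribromo-1H-indole, via nitro bromoenamine 6 (not isolated), via amino bromoenamine 7 (not isolated)
Conditions: NBS (1.0 equiv), DMF, −40 → 0 °C; then B2(OH)4 (3.3 equiv), 4,4'-bipyridine (2 mol %), H2O (5 equiv), 0 °C → rt; then AcOH (5 equiv), 45 °C (one flask)
Reagents that add atoms: N-bromosuccinimide (NBS), O=C1CCC(=O)N1Br
Why: Proposed new method: a brominative Leimgruber–Batcho ring closure in which NBS attacks the only nucleophilic carbon of 5 (the aryl-bearing enamine carbon, future C3) and succinimide anion removes the now acidic benzylic proton to give neutral 6; the metal-free, non-acidic B2(OH)4/4,4'-bipyridine couple then deoxygenates ArNO2 to ArNH2 (7) without electron transfer into C–Br bonds, and AcOH triggers 5-exo-trig attack of the aniline nitrogen on the C-protonated enamine CH (N1–C2 bond), after which loss of Me2NH and of the C3 proton aromatises to 8 with C3–Br kept; the closest known reaction types are the Leimgruber–Batcho reductive cyclisation, C-acylation of the same nitrostyryl enamines at this carbon and NBS bromination of enamines, whereas ring closure of a C-brominated enamine to a 3-bromoindole has not been shown; no stereocentre is formed and the geometry of 6 and 7 is lost on C-protonation.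

## Compound list
1 | 2-nitrotoluene | Cc1ccccc1[N+](=O)[O-] | starting material
2 | 4-bromo-2-nitrotoluene | Cc1ccc(Br)cc1[N+](=O)[O-] | intermediate
3 | 2-bromo-6-nitrotoluene | Cc1c(Br)cccc1[N+](=O)[O-] | intermediate
4 | 2,4-dibromo-6-nitrotoluene | Cc1c(Br)cc(Br)cc1[N+](=O)[O-] | intermediate
5 | (E)-2-(2,4-dibromo-6-nitrophenyl)-N,N-dimethylethen-1-amine | CN(C)/C=C/c1c(Br)cc(Br)cc1[N+](=O)[O-] | intermediate
6 | (Z)-2-bromo-2-(2,4-dibromo-6-nitrophenyl)-N,N-dimethylethen-1-amine (NMe2 anti to the aryl group) | CN(C)/C=C(\Br)c1c(Br)cc(Br)cc1[N+](=O)[O-] | intermediate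
7 | (Z)-3,5-dibromo-2-[1-bromo-2-(dimethylamino)ethenyl]aniline | CN(C)/C=C(\Br)c1c(Br)cc(Br)cc1N | intermediate
8 | 3,4,6-tribromo-1H-indole | Brc1cc(Br)c2c(Br)c[nH]c2c1 | target

## Step count and risks
Total step count: 3. Longest linear sequence: 3.

**Most likely to fail, first: step 3 (the new step).**
- C3–Br may be lost, either by reduction of the C-protonated bromoenamine or by transfer of electrophilic bromine to the free aniline ring.
- Excess NBS may give a gem-dibromo species.
- Incomplete reduction may lead to a 1-hydroxyindole.

The fallback uses only known chemistry, sets out from 5 and comes back at 8. Classical Leimgruber–Batcho reductive cyclisation (Fe powder, AcOH, 80 °C) gives 4,6-dibromo-1H-indole F1. Electrophilic bromination at the most nucleophilic position C3 (NBS 1.0 equiv, DMF, 0 °C) then gives 8. Any debrominated material from the failed new step is this same indole and can be carried through the same bromination.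

**Second: step 1.** The second bromination may stall at the monobromides or leave a mixture that is hard to purify. The fallback sets out from 2 (isolated after one equivalent of NBS) and comes back at 4. It brings in the second bromine as bromide on a nitrogen handle instead of as an electrophile.
- Nitration (HNO3, H2SO4, 0 → 50 °C) gives 4-bromo-2,6-dinitrotoluene F2.
- Because this dinitro compound is symmetric, Zinin mono-reduction ((NH4)2S, aq. EtOH, reflux) can give only 5-bromo-2-methyl-3-nitroaniline F3.
- Diazotisation (NaNO2, aq. HBr, 0 °C) gives 5-bromo-2-methyl-3-nitrobenzenediazonium bromide F4.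
- Sandmeyer reaction (CuBr, aq. HBr, 60 °C) delivers 4.

**Third: step 2.** The CH3 group sits between Br and NO2, so condensation may be slow, and 5 is sensitive to hydrolysis. The fallback sets out from 4 and comes back at 5. It replaces aminomethylenation by hydroxymethylation, oxidation and condensation.
- Paraformaldehyde with catalytic KOH in DMSO at rt gives 2-(2,4-dibromo-6-nitrophenyl)ethan-1-ol F5.
- Dess–Martin periodinane (CH2Cl2, rt) gives (2,4-dibromo-6-nitrophenyl)acetaldehyde F6.
- Condensation with Me2NH (2 M in THF, 4 Å molecular sieves, rt) gives 5.

Further compounds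
F1 | step 3 | 4,6-dibromo-1H-indole | Brc1cc(Br)c2cc[nH]c2c1
F2 | step 1 | 4-bromo-2,6-dinitrotoluene | Cc1c(cc(Br)cc1[N+](=O)[O-])[N+](=O)[O-]
F3 | step 1 | 5-bromo-2-methyl-3-nitroaniline | Cc1c(N)cc(Br)cc1[N+](=O)[O-]
F4 | step 1 | 5-bromo-2-methyl-3-nitrobenzenediazonium bromide | Cc1c(cc(Br)cc1[N+](=O)[O-])[N+]#N.[Br-]
F5 | step 2 | 2-(2,4-dibromo-6-nitrophenyl)ethan-1-ol | OCCc1c(Br)cc(Br)cc1[N+](=O)[O-]
F6 | step 2 | (2,4-dibromo-6-nitrophenyl)acetaldehyde | O=CCc1c(Br)cc(Br)cc1[N+](=O)[O-]
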